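The pyrrole ring is built in one step across the C2–C3 and C4–C5 bonds. The N1–C2–C5 triad, with the carboxyl on C2, is the skeleton of an α-isocyano ester, while the neighbouring C3/C4 pair, which bears two identical substituents, maps onto a symmetric alkyne diester whose carboxyls later give way to bromine. A copper-catalysed formal [3+2] union of methyl isocyanoacetate and di-tert-butyl acetylenedicarboxylate thus delivers the aromatic ring with a base-labile methyl ester at C2 and acid-labile tert-butyl esters at C3/C4. N-Methylation, acidolysis, threefold bromination (one C–H, two ipso-decarboxylative) and saponification complete the synthesis.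

Key step: step 1

Remark: the target has no stereocentre, so no configuration has to be set or preserved.

Step 1
Reactants: 1 methyl isocyanoacetate; 2 di-tert-butyl acetylenedicarboxylate
Product: 4 3,4-di-tert-butyl 2-methyl 1H-pyrrole-2,3,4-tricarboxylate, via 2H-pyrrole tautomer 3 (not isolated)
Conditions: Cu2O (5 mol %), 1,10-phenanthroline (10 mol %), 1,4-dioxane, 80–100 °C, slow addition of 2 to 1 (1.2 equiv)
Reagents that add atoms: none
Why: The phenanthroline-ligated monovalent copper generated from Cu2O coordinates the isocyanide and allows removal of the acidified α-C–H of 1, giving an α-cuprated isocyanoacetate that adds in 1,4-fashion to ynoate 2 to forge C2–C3; the vinylcopper so formed attacks the terminal isocyanide carbon to forge C4–C5, and protodemetallation by fresh 1 releases 2H-pyrrole 3 and restarts the cycle. A 1,5-hydrogen shift (or base-mediated prototropy) from the sp3 C2 of 3 to nitrogen then gives aromatic 4. The closest known reaction type is the copper-catalysed formal [3+2] cycloaddition of α-isocyano esters with electron-poor alkynes to pyrrole-2-carboxylates, a relative of the Barton–Zard and van Leusen pyrrole syntheses. The single ring is closed in a 5-endo-dig mode at the isocyanide carbon. No stereocentre remains, because the transient sp3 C2 of 3 is planarised on aromatisation. Regioselectivity is not an issue because 2 is symmetric; the selectivity needed is C–C addition over conjugate addition of the product N–H to a second alkyne, which slow addition of 2, the excess of 1 and the bulk of the tert-butyl esters should secure.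

Step 2
Reactants: 4 3,4-di-tert-butyl 2-methyl 1H-pyrrole-2,3,4-tricarboxylate; 5 iodomethane
Product: 6 3,4-di-tert-butyl 2-methyl 1-methyl-1H-pyrrole-2,3,4-tricarboxylate
Conditions: MeI (1.5 equiv), K2CO3 (2 equiv), DMF, rt
Reagents that add atoms: iodomethane 5, CI
Why: The N–H of 4 is strongly acidified by three ester groups, so carbonate should generate the pyrrolide, which undergoes SN2 N-alkylation with iodomethane while all three esters stay untouched.

Step 3
Reactants: 6 3,4-di-tert-butyl 2-methyl 1-methyl-1H-pyrrole-2,3,4-tricarboxylate
Product: 7 2-(methoxycarbonyl)-1-methyl-1H-pyrrole-3,4-dicarboxylic acid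
Conditions: TFA/CH2Cl2 (1:1), rt
Reagents that add atoms: none
Why: Acidolysis of tert-butyl esters proceeds by alkyl–oxygen cleavage with loss of isobutene (AAL1), a pathway closed to the C2 methyl ester, and the triply acylated ring is too electron-poor to be tert-butylated or protodecarboxylated at room temperature.

Step 4
Reactants: 7 2-(methoxycarbonyl)-1-methyl-1H-pyrrole-3,4-dicarboxylic acid; 8 N-bromosuccinimide
Product: 11 methyl 3,4,5-tribromo-1-methyl-1H-pyrrole-2-carboxylate, via 5-bromo diacid 9 (not isolated), via 4,5-dibromo monoacid 10 (not isolated)
Conditions: NBS (3.3 equiv), LiOAc (0.2 equiv), MeCN/H2O (9:1), 0 °C to 50 °C, dark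
Reagents that add atoms: N-bromosuccinimide 8, O=C1CCC(=O)N1Br
Why: Electrophilic bromination of the free C5–H followed by two ipso-bromodecarboxylations (Hunsdiecker-type halodecarboxylation of pyrrolecarboxylic acids, in which the bromonium equivalent attacks the carboxyl-bearing ring carbon and CO2 leaves from the Wheland intermediate) should replace both acids by bromine, C4 expected before the more deactivated C3, while the C2 methyl ester cannot be expelled and is retained.

Step 5
Reactants: 11 methyl 3,4,5-tribromo-1-methyl-1H-pyrrole-2-carboxylate
Product: 13 3,4,5-tribromo-1-methyl-1H-pyrrole-2-carboxylic acid, via lithium carboxylate 12 (not isolated)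
Conditions: LiOH·H2O (3 equiv), THF/MeOH/H2O (3:1:1), rt to 40 °C; then 1 M HCl to pH 2
Reagents that add atoms: lithium hydroxide, [Li+].[OH-]
Why: Saponification by acyl substitution with hydroxide (BAc2) and subsequent acidification should give the acid, the ring bromides being safe because the π-excessive pyrrole does not support nucleophilic aromatic substitution under these mild conditions.

Compound list
1 | methyl isocyanoacetate | [C-]#[N+]CC(=O)OC | starting material
2 | di-tert-butyl acetylenedicarboxylate | CC(C)(C)OC(=O)C#CC(=O)OC(C)(C)C | starting material
3 | 3,4-di-tert-butyl 2-methyl 2H-pyrrole-2,3,4-tricarboxylate (racemic, transient) | COC(=O)C1N=CC(C(=O)OC(C)(C)C)=C1C(=O)OC(C)(C)C | intermediate (not isolated)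
4 | 3,4-di-tert-butyl 2-methyl 1H-pyrrole-2,3,4-tricarboxylate | COC(=O)c1[nH]cc(C(=O)OC(C)(C)C)c1C(=O)OC(C)(C)C | intermediate
5 | iodomethane | CI | starting material
6 | 3,4-di-tert-butyl 2-methyl 1-methyl-1H-pyrrole-2,3,4-tricarboxylate | COC(=O)c1n(C)cc(C(=O)OC(C)(C)C)c1C(=O)OC(C)(C)C | intermediate
7 | 2-(methoxycarbonyl)-1-methyl-1H-pyrrole-3,4-dicarboxylic acid | COC(=O)c1n(C)cc(C(=O)O)c1C(=O)O | intermediate
8 | N-bromosuccinimide | O=C1CCC(=O)N1Br | starting material
9 | 5-bromo-2-(methoxycarbonyl)-1-methyl-1H-pyrrole-3,4-dicarboxylic acid | COC(=O)c1n(C)c(Br)c(C(=O)O)c1C(=O)O | intermediate (not isolated)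
10 | 4,5-dibromo-2-(methoxycarbonyl)-1-methyl-1H-pyrrole-3-carboxylic acid | COC(=O)c1n(C)c(Br)c(Br)c1C(=O)O | intermediate (not isolated)
11 | methyl 3,4,5-tribromo-1-methyl-1H-pyrrole-2-carboxylate | COC(=O)c1n(C)c(Br)c(Br)c1Br | intermediate
12 | lithium 3,4,5-tribromo-1-methyl-1H-pyrrole-2-carboxylate | [Li+].[O-]C(=O)c1n(C)c(Br)c(Br)c1Br | intermediate (not isolated)
13 | 3,4,5-tribromo-1-methyl-1H-pyrrole-2-carboxylic acid | Cn1c(Br)c(Br)c(Br)c1C(=O)O | target

Total step count: 5. Longest linear sequence: 5 steps (1 and 2 to 13).

Steps most likely to fail

Step 1 (key step). The alkyne may be consumed off-cycle, either by conjugate addition of the acidic N–H of the product to a second alkyne or by uncatalysed isocyanide–ynoate oligomerisation, so that ring formation stalls. The fallback sets out from 1 and swaps the alkyne for the corresponding alkene, purchased di-tert-butyl fumarate (CC(C)(C)OC(=O)/C=C/C(=O)OC(C)(C)C). Cu2O- or AgOAc-catalysed Michael addition and cyclisation of the α-isocyano ester onto the fumarate should give 3,4-di-tert-butyl 2-methyl 3,4-dihydro-2H-pyrrole-2,3,4-tricarboxylate F1 as a racemic diastereomer mixture, whose three stereocentres are erased in the next operation. This intermediate has no acidic pyrrole N–H to intercept the acceptor. Dehydrogenation with DDQ (toluene, 80 °C) and tautomerisation then rejoin the route at 4.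

Step 4. The ipso attack at the ester-deactivated C3 and C4 may stall after C5 bromination, leaving partly brominated acids, or the brominating agent may be used up unproductively. The fallback sets out from 7 and removes both carboxyls first by copper-mediated protodecarboxylation (Cu2O, 1,10-phenanthroline, NMP/quinoline, 170 °C). This should give methyl 1-methyl-1H-pyrrole-2-carboxylate F2. Exhaustive electrophilic aromatic bromination of its three free ring positions with Br2 (3.5 equiv, AcOH, rt to 60 °C) then rejoins the route at 11.

Step 5. Acyl substitution at the ester flanked by the N-methyl group and the C3 bromine may be slow, and forcing it invites attack of hydroxide on the ring bromides or debromination. The fallback sets out from 11 and breaks the O–CH3 bond instead of the acyl C–O bond: SN2 demethylation with LiI in refluxing pyridine should give the lithium carboxylate directly, rejoining the route at 12, which is acidified as in step 5 to give 13. No compound outside the list is formed (F0).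

Further compounds
F1 | step 1 | 3,4-di-tert-butyl 2-methyl 3,4-dihydro-2H-pyrrole-2,3,4-tricarboxylate (racemic, diastereomer mixture) | COC(=O)C1N=CC(C(=O)OC(C)(C)C)C1C(=O)OC(C)(C)C
F2 | step 4 | methyl 1-methyl-1H-pyrrole-2-carboxylate | COC(=O)c1cccn1C
F0 | step 5 | none | none
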